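The runs stem from a simulated flask for substances that don't exist; scatter was added.

We have no constants, so we read one from the readings: how long the catalyst stays at work.

| flask | substrate | free catalyst | product | time |
|---|---|---|---|---|
| eta | 0.600 M | 0.00300 M |  |  |
| delta | 0.360 M | 0.00300 M |  |  |
| alpha | 0.600 M | 0.00300 M | 0.180 M |  |
| zeta | 0.300 M | 0.00900 M |  | 82 h |

| eta run: time / h | eta run: [product] / M | delta run: time / h | delta run: [product] / M | alpha run: time / h | alpha run: [product] / M |
|---|---|---|---|---|---|
| 3.6 | 0.046 | 3.6 | 0.023 | 3.6 | 0.230 |
| 11 | 0.124 | 11 | 0.071 | 11 | 0.308 |
| 21 | 0.214 | 21 | 0.096 | 21 | 0.394 |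
| 33 | 0.259 | 33 | 0.133 | 33 | 0.448 |
| 48 | 0.317 | 48 | 0.146 | 48 | 0.492 |
| 64 | 0.342 | 64 | 0.180 | 64 | 0.521 |
| 82 | 0.383 | 82 | 0.194 | 82 | 0.573 |

(scatter of a reading: 0.006 M)

- apparent order in [substrate] of the starting rate, round the charge of the eta run (the rate where two percent of its substrate have turned into product) (one fixed amount of product, the same in the runs compared)
- the delta run starts with 0.240 M less of substrate than the eta run, and with no product. Compared where both hold the same amount of substrate, once fifteen percent of what the delta run was charged with has turned into product, is the delta run faster, slower or alike (within a tenth)?
- product in the zeta run at 82 h, as a share of the substrate charged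

- Overall: substrate -> product, with free catalyst as catalyst.
- Constant volume, constant temperature.
- What is held in complexes is read along with the free species.
- An order is taken over about fifteen percent of the charge, up and down.

Added product changes little: at 21 h the alpha run, net of its spike, stands at 0.214 M and the eta run at 0.214 M. Now we compare two flasks holding about 0.313 M of substrate. The delta run, aged 7.30 h, makes 0.00649 M/h, and the eta run, aged 40.5 h, makes 0.00387 M/h. So the delta run reads faster than the eta run, with a ratio of 1.68.

We assume, untested by these runs, that catalyst dies in pairs, so activity falls as the reciprocal of one plus age over τ. The ratio then gives the working life τ, the age at which activity has halved, as a reading of 41.7 h. On that assumption τ shortens in proportion to the catalyst charge, so we estimate 13.9 h for the zeta run. Its full-strength time, τ times the logarithm of one plus age over τ, is then 32.7% of the 82 h, about a third. Treating substrate as first order, the delta run's last reading gives 0.0171 /h, and multiplying this by the catalyst ratio of 3.00 for the zeta run, we expect 74.7%.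

The forecast says 1.25, faster and 85%, holding that “the catalyst is dying with time”. Its 85% is what the eta run gives with its clock scaled as if first order in everything but substrate.

The simulation gives 1.1, faster and 55.1%, the last below both our figure and the forecast's.

    free catalyst + substrate ⇌ catalyst-substrate complex, settled at all times (6.820 /M)
    catalyst-substrate complex + substrate ⇌ doubly bound catalyst, settled at all times (0.5200 /M)
    doubly bound catalyst → product + catalyst-substrate complex (23.15 /h)
    2 free catalyst → 2 spent catalyst (223.2 /M/h)
    substrate → product (0.004464 /h)

The zeta run reaches 55.1% rather than 93.4% because free catalyst passes into spent catalyst. Counted first order in substrate, those two yields leave 29.5% of the clock, against the 32.7% from τ. In the delta run, whose last reading gave 0.0171 /h, τ puts half of the charge at 68.5 h, and that run stood there at 69.9 h.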